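The three-carbon chain is read as a vinyl unit (C1–C2) inserted between ring B (3,4-dimethoxyphenyl) and the benzyl group C3–ring A (2,4,6-trimethoxyphenyl), the C2 hydroxyl being a masked boron. Everything rests on an enantioselective palladium-catalysed conjunctive cross-coupling. An achiral four-coordinate vinyl(benzyl)borate meets the ring B aryl bromide, and one operation forms the C1–aryl bond to ring B and the C2–C3 bond and sets the C2 stereocentre under ligand control. The feature exploited is the 1,2-relationship between carbinol carbon C2 and benzylic carbon C1, with C2 flanked by two benzylic methylenes. Stereoretentive C–B oxidation then gives the target.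

Key step: step 2

Labels: C1 is the CH2 on ring B, C2 is the carbinol carbon, and C3 is the CH2 on ring A. The target is the (S) enantiomer (priorities OH > C3 > C1 > H).

Assumption: the sense of induction of the ferrocenyl bisphosphine in step 2 is assigned by analogy with aryl- and alkyl-migrating vinyl borates. If the opposite sense is found, the equally commercial (SP,S′P),(R,R) antipode is used and nothing else changes.

Step 1
Reactants: 1 1,3,5-trimethoxybenzene; 2 2-(chloromethyl)-4,4,5,5-tetramethyl-1,3,2-dioxaborolane
Product: 5 2-(2,4,6-trimethoxybenzyl)-4,4,5,5-tetramethyl-1,3,2-dioxaborolane, via 2,4,6-trimethoxyphenyllithium 3 (not isolated), via lithium aryl(chloromethyl)borate 4 (not isolated)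
Conditions: n-BuLi, THF, 0 °C to rt; then 2, −78 °C to rt
Reagents that add atoms: none
Why: Directed ortho-lithiation between two methoxy groups gives 3, which adds to the boron of 2, and ate complex 4 then undergoes a Matteson-type 1,2-metallate shift of the electron-rich aryl group with loss of chloride, placing C3 between ring A and boron.

Step 2
Reactants: 5 2-(2,4,6-trimethoxybenzyl)-4,4,5,5-tetramethyl-1,3,2-dioxaborolane; 6 vinylmagnesium bromide; 7 4-bromo-1,2-dimethoxybenzene (4-bromoveratrole)
Product: 9 (S)-2-[1-(3,4-dimethoxyphenyl)-3-(2,4,6-trimethoxyphenyl)propan-2-yl]-4,4,5,5-tetramethyl-1,3,2-dioxaborolane, via bromomagnesium vinyl(benzyl)borate 8 (not isolated)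
Conditions: 6, NaOTf (sodium trifluoromethanesulfonate, 3 equiv), THF, 0 °C to rt; then 7, Pd(OAc)2 (2 mol%), (RP,R′P)-1,1′-bis[bis(4-methoxy-3,5-dimethylphenyl)phosphino]-2,2′-bis[(S)-α-(dimethylamino)benzyl]ferrocene (2.4 mol%), THF, 60 °C
Reagents that add atoms: none
Why: Vinylmagnesium bromide adds to the boron of 5 (NaOTf assists the addition and later removes bromide as NaBr) to give the four-coordinate borate 8, while 7 adds oxidatively to zerovalent palladium to give a cationic aryl complex of divalent palladium. This electrophilic palladium binds the vinyl π bond of 8 and triggers a 1,2-metallate shift in which the 2,4,6-trimethoxybenzyl group moves from boron to the boron-bearing carbon C2 anti to the metal while palladium takes the terminal carbon C1, and reductive elimination then forges the C1–C(aryl) bond to ring B. The reaction type is the known enantioselective palladium-catalysed three-component conjunctive cross-coupling of vinylboron ate complexes with aryl halides or triflates, here applied to a primary benzylic migrating group. No ring is closed. The single new stereocentre C2 is controlled by the twofold-symmetric ferrocenyl bisphosphine, which should place palladium on the Re face of C2 so that the benzyl group arrives on the Si face and (S)-9 results. The metallate shift must outrun direct Suzuki-type transfer of vinyl or benzyl, and reductive elimination must outrun β-hydride elimination, which the halide-depleted cationic palladium, the wide bite angle of the ligand and the high migratory aptitude of the electron-rich benzyl group should secure, while regiochemistry is fixed because the migrating group can only land on the carbon next to boron.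

Step 3
Reactants: 9 (S)-2-[1-(3,4-dimethoxyphenyl)-3-(2,4,6-trimethoxyphenyl)propan-2-yl]-4,4,5,5-tetramethyl-1,3,2-dioxaborolane
Product: 10 hypophaol = (S)-1-(3,4-dimethoxyphenyl)-3-(2,4,6-trimethoxyphenyl)propan-2-ol
Conditions: 30% H2O2, 3 M NaOH, THF, 0 °C to rt
Reagents that add atoms: hydrogen peroxide, OO
Why: Hydroperoxide adds to boron and the secondary alkyl group migrates from boron to oxygen with retention (stereospecific boronic ester oxidation), so the (S) centre of 9 should become the (S) carbinol while the five aryl methyl ethers are inert to cold basic peroxide.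

Compound list
1 | 1,3,5-trimethoxybenzene | COc1cc(OC)cc(OC)c1 | starting material
2 | 2-(chloromethyl)-4,4,5,5-tetramethyl-1,3,2-dioxaborolane | ClCB1OC(C)(C)C(C)(C)O1 | starting material
3 | 2,4,6-trimethoxyphenyllithium | [Li]c1c(OC)cc(OC)cc1OC | intermediate
4 | lithium (chloromethyl)(2,4,6-trimethoxyphenyl)(pinacolato)borate | [Li+].ClC[B-]1(c2c(OC)cc(OC)cc2OC)OC(C)(C)C(C)(C)O1 | intermediate
5 | 2-(2,4,6-trimethoxybenzyl)-4,4,5,5-tetramethyl-1,3,2-dioxaborolane | COc1cc(OC)c(CB2OC(C)(C)C(C)(C)O2)c(OC)c1 | intermediate
6 | vinylmagnesium bromide | C=C[Mg]Br | starting material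
7 | 4-bromo-1,2-dimethoxybenzene | COc1ccc(Br)cc1OC | starting material
8 | bromomagnesium vinyl(2,4,6-trimethoxybenzyl)(pinacolato)borate | C=C[B-]1(Cc2c(OC)cc(OC)cc2OC)OC(C)(C)C(C)(C)O1.[Mg+]Br | intermediate
9 | (S)-2-[1-(3,4-dimethoxyphenyl)-3-(2,4,6-trimethoxyphenyl)propan-2-yl]-4,4,5,5-tetramethyl-1,3,2-dioxaborolane | COc1cc(OC)c(C[C@@H](B2OC(C)(C)C(C)(C)O2)Cc3ccc(OC)c(OC)c3)c(OC)c1 | intermediate
10 | hypophaol, (S)-1-(3,4-dimethoxyphenyl)-3-(2,4,6-trimethoxyphenyl)propan-2-ol | COc1cc(OC)c(C[C@@H](O)Cc2ccc(OC)c(OC)c2)c(OC)c1 | target

Total step count: 3. Longest linear sequence: 3 (1 to 5 to 9 to 10).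

Steps most likely to fail

Step 2.
- **Risk:** direct Suzuki-type transfer of the vinyl or benzyl group from boron to palladium, β-hydride elimination after the shift, slow oxidative addition of the electron-rich bromide, or eroded facial selectivity caused by the bulky di-ortho-substituted migrating group.
- **Fallback (sets out from 3, generated from 1 as in step 1, and returns at 10):** the stereocentre is bought instead of made, and the same C1–ring B bond is formed by epoxide opening. Aryllithium 3 is treated at −78 °C with (R)-epichlorohydrin (ClC[C@H]1CO1) and BF3·OEt2. This should open the oxirane at its terminal carbon to give (R)-1-chloro-3-(2,4,6-trimethoxyphenyl)propan-2-ol F1. NaOH in methanol closes it to (R)-2-(2,4,6-trimethoxybenzyl)oxirane F2 without touching the stereocentre. 3,4-Dimethoxyphenylmagnesium bromide F3, made from 7 and magnesium turnings in THF, then opens F2 at the unsubstituted carbon under CuI catalysis (−30 °C to 0 °C) and should give 10 directly.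

Step 1.
- **Risk:** sluggish 1,2-migration in the hindered ate complex, competing attack of the aryllithium at the chloromethyl carbon, or protodeboronation of the electron-rich benzylic boronate during purification.
- **Fallback (sets out from 1 and returns at 5):** the benzylic C–B bond is made by insertion of a diazo carbon into a B–H bond instead of by aryl migration. Vilsmeier–Haack formylation of 1 (POCl3, DMF) should give 2,4,6-trimethoxybenzaldehyde F4. Condensation with p-toluenesulfonyl hydrazide in methanol should give (E)-N'-(2,4,6-trimethoxybenzylidene)-4-methylbenzenesulfonohydrazide F5. Heating F5 with NaH and pinacolborane in toluene should release 2-(diazomethyl)-1,3,5-trimethoxybenzene F6 by Bamford–Stevens fragmentation. The borane traps F6 through ate formation, 1,2-hydride shift and loss of nitrogen, giving 5.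

Step 3.
- **Risk:** protodeboronation in the strongly basic aqueous medium, slow oxidation at the crowded secondary boronate, or oxidative attack of excess peroxide on the very electron-rich ring A.
- **Fallback (sets out from 9 and returns at 10):** the boron is first turned into a species that is oxidised under near-neutral conditions. Compound 9 is stirred with aqueous KHF2 in methanol to give potassium (S)-[1-(3,4-dimethoxyphenyl)-3-(2,4,6-trimethoxyphenyl)propan-2-yl]trifluoroborate F7, which is freed from pinacol by trituration. F7 is then oxidised with one equivalent of KHSO5 (used as 2KHSO5·KHSO4·K2SO4) in acetone–water at rt within minutes. This is a stereoretentive trifluoroborate oxidation that should give 10.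

Further compounds
F1 | step 2 | (R)-1-chloro-3-(2,4,6-trimethoxyphenyl)propan-2-ol | COc1cc(OC)c(C[C@@H](O)CCl)c(OC)c1
F2 | step 2 | (R)-2-(2,4,6-trimethoxybenzyl)oxirane | COc1cc(OC)c(C[C@@H]2CO2)c(OC)c1
F3 | step 2 | 3,4-dimethoxyphenylmagnesium bromide | COc1ccc([Mg]Br)cc1OC
F4 | step 1 | 2,4,6-trimethoxybenzaldehyde | COc1cc(OC)c(C=O)c(OC)c1
F5 | step 1 | (E)-N'-(2,4,6-trimethoxybenzylidene)-4-methylbenzenesulfonohydrazide | COc1cc(OC)c(/C=N/NS(=O)(=O)c2ccc(C)cc2)c(OC)c1
F6 | step 1 | 2-(diazomethyl)-1,3,5-trimethoxybenzene | COc1cc(OC)c(C=[N+]=[N-])c(OC)c1
F7 | step 3 | potassium (S)-[1-(3,4-dimethoxyphenyl)-3-(2,4,6-trimethoxyphenyl)propan-2-yl]trifluoroborate | COc1cc(OC)c(C[C@@H]([B-](F)(F)F)Cc2ccc(OC)c(OC)c2)c(OC)c1.[K+]
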